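**Retrosynthetic overview**
- The last C–C bond is C9–C10. A visible-light radical 6-exo cyclisation closes lactone ring B and sets C9, C10 and C5. The C16=C17 alkene is masked as a thioether until afterwards.
- The cyclisation substrate is an ester made from a ring C/D hydroxy acid and an achiral ring A allylic chloride by carboxylate alkylation.
- Ring D is closed by a C8–C15 aldol addition of a ring C β-keto ester. An Evans–Tishchenko step then gives the 15-acetate and the 9-hydroxyl group.
- Ring C and its C13 stereocentre come from (+)-nopinone by C-acylation and cyclobutane opening.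
- Ring A comes from a Diels–Alder reaction followed by bis-allylic oxidation. Ring order: C (bought), D, A (separate branch), B last.

Assumption: ent-kaurane numbering (C1–C20) is used for positions in the text. Centres that are labile or destroyed later are left undefined: the α-carbon of the β-keto esters, the thioether-bearing C16, the aminal carbon of 20 and the sulfur of 22.

Step 1
Reactants: 1 (+)-nopinone, (1R,5S)-6,6-dimethylbicyclo[3.1.1]heptan-2-one
Product: 2 allyl (1R,5R)-6,6-dimethyl-2-oxobicyclo[3.1.1]heptane-3-carboxylate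
Conditions: NaH (2.2 equiv), diallyl carbonate (2 equiv), THF, reflux; aq. HCl work-up
Reagents that add atoms: diallyl carbonate, C=CCOC(=O)OCC=C
Why: In this crossed Claisen C-acylation the ketone can enolise only away from the bridgehead, so one β-keto ester forms and both bought stereocentres are untouched.

Step 2
Reactants: 2 allyl (1R,5R)-6,6-dimethyl-2-oxobicyclo[3.1.1]heptane-3-carboxylate
Product: 3 allyl (5R)-5-(2-bromopropan-2-yl)-2-oxocyclohexane-1-carboxylate
Conditions: HBr (33% in AcOH, 1.5 equiv), CH2Cl2, 0 °C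
Reagents that add atoms: hydrogen bromide, Br
Why: In this acid-induced fragmentation of a cyclobutyl ketone the strained bond that overlaps with the protonated carbonyl breaks to a tertiary cation, bromide traps it, and the future C13 remains as the only fixed stereocentre.

Step 3
Reactants: 3 allyl (5R)-5-(2-bromopropan-2-yl)-2-oxocyclohexane-1-carboxylate
Product: 5 allyl (5R)-2-acetoxy-5-(prop-1-en-2-yl)cyclohex-1-ene-1-carboxylate, via potassium enolate 4 (not isolated)
Conditions: KOt-Bu (2.1 equiv), THF, −20 °C; then Ac2O (1.2 equiv), −20 °C to rt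
Reagents that add atoms: acetic anhydride, CC(=O)OC(C)=O
Why: E2 elimination with a bulky base (Hofmann orientation, six methyl hydrogens against one hindered methine) gives the isopropenyl group, and O-acetylation of the enolate masks the β-keto ester for the next oxidation.

Step 4
Reactants: 5 allyl (5R)-2-acetoxy-5-(prop-1-en-2-yl)cyclohex-1-ene-1-carboxylate
Product: 7 allyl (5R)-2-acetoxy-5-(3-oxoprop-1-en-2-yl)cyclohex-1-ene-1-carboxylate, via allylic alcohol 6 (not isolated)
Conditions: SeO2 (20 mol %), t-BuOOH (2 equiv), CH2Cl2, rt; then MnO2 (excess), same flask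
Reagents that add atoms: tert-butyl hydroperoxide, CC(C)(C)OO
Why: The selenium dioxide allylic oxidation (ene reaction, then [2,3]-shift) picks the only electron-rich alkene, and MnO2 takes the allylic alcohol on to the enal.

Step 5
Reactants: 7 allyl (5R)-2-acetoxy-5-(3-oxoprop-1-en-2-yl)cyclohex-1-ene-1-carboxylate
Product: 10 allyl (1R,5R,7S)-7-hydroxy-2-oxo-6-[(phenylsulfanyl)methyl]bicyclo[3.2.1]octane-1-carboxylate (7-exo alcohol), via thioether enol acetate 8 (not isolated), via keto aldehyde 9 (not isolated)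
Conditions: PhSH (2.1 equiv), Et3N (1.0 equiv), CH2Cl2, 0 °C to rt
Reagents that add atoms: thiophenol, Sc1ccccc1
Why: A thia-Michael addition masks the enal alkene, thiolysis frees the β-keto ester, and its enolate closes ring D by a 5-exo intramolecular aldol addition that is possible only on the face of the C13 side chain (fixing quaternary C8), while the open transition state should turn the carbinol oxygen exo.

Step 6
Reactants: 10 allyl (1R,5R,7S)-7-hydroxy-2-oxo-6-[(phenylsulfanyl)methyl]bicyclo[3.2.1]octane-1-carboxylate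
Product: 12 allyl (1S,2R,5R,7R)-7-acetoxy-2-hydroxy-6-[(phenylsulfanyl)methyl]bicyclo[3.2.1]octane-1-carboxylate, via endo aldol 11 (not isolated)
Conditions: SmI2 (30 mol %), MeCHO (10 equiv), THF, −10 °C to rt
Reagents that add atoms: acetaldehyde, CC=O
Why: This is an Evans–Tishchenko reduction inside the aldol–Tishchenko manifold, in which the trivalent samarium alkoxide equilibrates 10 and 11 by retro-aldol and aldol addition, and only the endo hemiacetal of 11 can pass hydride to the C9 ketone, which irreversibly sets the endo 15-acetate and leaves the 9-hydroxyl free.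

Step 7
Reactants: 12 allyl (1S,2R,5R,7R)-7-acetoxy-2-hydroxy-6-[(phenylsulfanyl)methyl]bicyclo[3.2.1]octane-1-carboxylate
Product: 13 (1S,2R,5R,7R)-7-acetoxy-2-hydroxy-6-[(phenylsulfanyl)methyl]bicyclo[3.2.1]octane-1-carboxylic acid
Conditions: Pd(PPh3)4 (3 mol %), morpholine (1.5 equiv), THF, 0 °C
Reagents that add atoms: none
Why: In this Tsuji–Trost deallylation zerovalent palladium ionises the only allylic ester present, morpholine traps the allyl group, and the acetate and the thioether are left alone.

Step 8
Reactants: 14 4-chlorobut-2-yn-1-ol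
Product: 15 4-chlorobut-2-ynal
Conditions: MnO2 (10 equiv), CH2Cl2, rt
Reagents that add atoms: none
Why: MnO2 oxidises the propargylic alcohol and stops at the aldehyde.

Step 9
Reactants: 15 4-chlorobut-2-ynal; 16 4-methylpenta-1,3-diene
Product: 17 2-(chloromethyl)-6,6-dimethylcyclohexa-1,4-diene-1-carbaldehyde
Conditions: 16 (4 equiv), BHT (cat.), toluene, 90 °C, sealed tube
Reagents that add atoms: none
Why: In this Diels–Alder reaction of a slim ynal the unsubstituted, more nucleophilic diene terminus bonds to the β-carbon ("ortho" rule), which places the gem-dimethyl carbon next to the formyl-bearing carbon and creates no stereocentre.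

Step 10
Reactants: 17 2-(chloromethyl)-6,6-dimethylcyclohexa-1,4-diene-1-carbaldehyde
Product: 18 2-(chloromethyl)-6,6-dimethyl-3-oxocyclohexa-1,4-diene-1-carbaldehyde
Conditions: Mn(OAc)3·2H2O (10 mol %), t-BuOOH (5 equiv), EtOAc, 3 Å MS, rt
Reagents that add atoms: tert-butyl hydroperoxide, CC(C)(C)OO
Why: A peroxy-radical oxidation converts the single doubly allylic CH2 into the cross-conjugated dienone, and the quaternary carbon blocks aromatisation.

Step 11
Reactants: 13 (1S,2R,5R,7R)-7-acetoxy-2-hydroxy-6-[(phenylsulfanyl)methyl]bicyclo[3.2.1]octane-1-carboxylic acid; 18 2-(chloromethyl)-6,6-dimethyl-3-oxocyclohexa-1,4-diene-1-carbaldehyde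
Product: 19 (2-formyl-3,3-dimethyl-6-oxocyclohexa-1,4-dien-1-yl)methyl (1S,2R,5R,7R)-7-acetoxy-2-hydroxy-6-[(phenylsulfanyl)methyl]bicyclo[3.2.1]octane-1-carboxylate
Conditions: Cs2CO3 (1.0 equiv), NaI (10 mol %), DMF, 0 °C to rt
Reagents that add atoms: none
Why: SN2 alkylation of the carboxylate at the primary allylic chloride avoids any attack at the hindered bridgehead acyl carbon, and 18 has no enolisable hydrogen.

Step 12
Reactants: 19 (2-formyl-3,3-dimethyl-6-oxocyclohexa-1,4-dien-1-yl)methyl (1S,2R,5R,7R)-7-acetoxy-2-hydroxy-6-[(phenylsulfanyl)methyl]bicyclo[3.2.1]octane-1-carboxylate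
Product: 21 17-(phenylsulfanyl)-16,17-dihydro derivative of the target (5R,8S,9S,10S,13R,15R), via alkoxybenzoxazoline 20 (not isolated)
Conditions: 5,7-di-tert-butyl-3-phenylbenzoxazolium tetrafluoroborate (1.2 equiv), pyridine (1.2 equiv), MTBE, rt; then [Ir(ppy)2(dtbbpy)]PF6 (2 mol %), CsOPiv (20 mol %), MTBE/DMSO, 0.005 M, 450 nm LEDs, 45 °C
Reagents that add atoms: none
Why: Proposed new method: the excited iridium complex oxidises aminal 20, and loss of a proton followed by β-scission releases the nucleophilic secondary C9 radical; this radical adds 6-exo to C10, the β-carbon of the enal, which the C1 ketone activates further; attack comes from the exo face, away from the two-carbon bridge and its endo acetate (sets C9), with the flat C1 carbonyl side of ring A under ring C and the gem-dimethyl side outward (sets C10); the reduced iridium complex turns the α-formyl radical into the enolate, which is protonated opposite C20 and the axial methyl (sets C5); the thioether mask removes the allylic stabilisation that would otherwise let the C9 radical cleave the aligned C8–C15 bond, and a medium poor in hydrogen donors at gentle heat gives the slow ester rotamer time to react; the closest known reaction types are the photoredox deoxygenative Giese alkylation of alcohols and radical spirolactone formation, and what is new is the ester tether, the tetrasubstituted ene-dicarbonyl acceptor and the vicinal tertiary/quaternary pair.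

Step 13
Reactants: 21 17-(phenylsulfanyl)-16,17-dihydro derivative of the target
Product: 23 target CNP0108627.4, via sulfoxide 22 (not isolated)
Conditions: mCPBA (1.0 equiv), CH2Cl2, −78 °C; then toluene, CaCO3, 110 °C
Reagents that add atoms: none
Why: Sulfur is oxidised chemoselectively, and thermal syn elimination of the sulfoxide then uses the only β-hydrogen, at C16, so only the exocyclic C16=C17 alkene can form and no stereocentre is touched.

**Compound list**
1 | (+)-nopinone | O=C1CC[C@H]2C[C@@H]1C2(C)C | starting material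
2 | allyl (1R,5R)-6,6-dimethyl-2-oxobicyclo[3.1.1]heptane-3-carboxylate | C=CCOC(=O)C1C[C@H]2C[C@@H](C1=O)C2(C)C | intermediate
3 | allyl (5R)-5-(2-bromopropan-2-yl)-2-oxocyclohexane-1-carboxylate | CC(C)(Br)[C@@H]1CCC(=O)C(C1)C(=O)OCC=C | intermediate
4 | potassium enolate of allyl (5R)-2-oxo-5-(prop-1-en-2-yl)cyclohexane-1-carboxylate | C=C(C)[C@@H]1CCC([O-])=C(C1)C(=O)OCC=C.[K+] | intermediate
5 | allyl (5R)-2-acetoxy-5-(prop-1-en-2-yl)cyclohex-1-ene-1-carboxylate | C=C(C)[C@@H]1CCC(OC(C)=O)=C(C1)C(=O)OCC=C | intermediate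
6 | allyl (5R)-2-acetoxy-5-(3-hydroxyprop-1-en-2-yl)cyclohex-1-ene-1-carboxylate | C=C(CO)[C@@H]1CCC(OC(C)=O)=C(C1)C(=O)OCC=C | intermediate
7 | allyl (5R)-2-acetoxy-5-(3-oxoprop-1-en-2-yl)cyclohex-1-ene-1-carboxylate | C=C(C=O)[C@@H]1CCC(OC(C)=O)=C(C1)C(=O)OCC=C | intermediate
8 | allyl (5R)-2-acetoxy-5-[1-oxo-3-(phenylsulfanyl)propan-2-yl]cyclohex-1-ene-1-carboxylate | O=CC(CSc1ccccc1)[C@@H]1CCC(OC(C)=O)=C(C1)C(=O)OCC=C | intermediate
9 | allyl (5R)-2-oxo-5-[1-oxo-3-(phenylsulfanyl)propan-2-yl]cyclohexane-1-carboxylate | O=CC(CSc1ccccc1)[C@@H]1CCC(=O)C(C1)C(=O)OCC=C | intermediate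
10 | allyl (1R,5R,7S)-7-hydroxy-2-oxo-6-[(phenylsulfanyl)methyl]bicyclo[3.2.1]octane-1-carboxylate (exo alcohol) | c1ccccc1SCC1[C@@H]2CCC(=O)[C@](C2)(C(=O)OCC=C)[C@H]1O | intermediate
11 | allyl (1R,5R,7R)-7-hydroxy-2-oxo-6-[(phenylsulfanyl)methyl]bicyclo[3.2.1]octane-1-carboxylate (endo alcohol) | c1ccccc1SCC1[C@@H]2CCC(=O)[C@](C2)(C(=O)OCC=C)[C@@H]1O | intermediate
12 | allyl (1S,2R,5R,7R)-7-acetoxy-2-hydroxy-6-[(phenylsulfanyl)methyl]bicyclo[3.2.1]octane-1-carboxylate | c1ccccc1SCC1[C@@H]2CC[C@@H](O)[C@](C2)(C(=O)OCC=C)[C@@H]1OC(C)=O | intermediate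
13 | (1S,2R,5R,7R)-7-acetoxy-2-hydroxy-6-[(phenylsulfanyl)methyl]bicyclo[3.2.1]octane-1-carboxylic acid | c1ccccc1SCC1[C@@H]2CC[C@@H](O)[C@](C2)(C(=O)O)[C@@H]1OC(C)=O | intermediate
14 | 4-chlorobut-2-yn-1-ol | OCC#CCCl | starting material
15 | 4-chlorobut-2-ynal | O=CC#CCCl | intermediate
16 | 4-methylpenta-1,3-diene | CC(C)=CC=C | starting material
17 | 2-(chloromethyl)-6,6-dimethylcyclohexa-1,4-diene-1-carbaldehyde | O=CC1=C(CCl)CC=CC1(C)C | intermediate
18 | 2-(chloromethyl)-6,6-dimethyl-3-oxocyclohexa-1,4-diene-1-carbaldehyde | O=CC1=C(CCl)C(=O)C=CC1(C)C | intermediate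
19 | (2-formyl-3,3-dimethyl-6-oxocyclohexa-1,4-dien-1-yl)methyl ester of 13 | c1ccccc1SCC1[C@@H]2CC[C@@H](O)[C@](C2)(C(=O)OCC2=C(C=O)C(C)(C)C=CC2=O)[C@@H]1OC(C)=O | intermediate
20 | 2-alkoxy-5,7-di-tert-butyl-3-phenyl-2,3-dihydrobenzoxazole derived from 19 | c1ccccc1SCC1[C@@H]2CC[C@@H](OC3Oc4c(C(C)(C)C)cc(C(C)(C)C)cc4N3c3ccccc3)[C@](C2)(C(=O)OCC2=C(C=O)C(C)(C)C=CC2=O)[C@@H]1OC(C)=O | intermediate
21 | 17-(phenylsulfanyl)-16,17-dihydro target | c1ccccc1SCC1[C@@H]2CC[C@@H]3[C@](C2)(C(=O)OC[C@]32C(=O)C=CC(C)(C)[C@H]2C=O)[C@@H]1OC(C)=O | intermediate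
22 | sulfoxide of 21 | O=S(c1ccccc1)CC1[C@@H]2CC[C@@H]3[C@](C2)(C(=O)OC[C@]32C(=O)C=CC(C)(C)[C@H]2C=O)[C@@H]1OC(C)=O | intermediate
23 | CNP0108627.4 | C=C1[C@@H]2CC[C@@H]3[C@](C2)(C(=O)OC[C@]32C(=O)C=CC(C)(C)[C@H]2C=O)[C@@H]1OC(C)=O | target

**Step count:** 13 steps in total. The longest linear sequence is 10 steps (steps 1–7 and 11–13).

**The three steps most likely to fail**

Step 12 is the proposed new step. The risks are slow closure through the ester tether onto a fully substituted carbon, competing hydrogen abstraction, and residual ring D fragmentation. The fallback sets out from 13 and comes back at 21, and it makes the C9–C10 bond between two molecules with known chemistry.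
- Acid 13 reacts with chloromethyl chlorosulfate (NaHCO3, Bu4NHSO4, CH2Cl2/H2O) to give the chloromethyl ester F1.
- Propargyl alcohol is oxidised with MnO2 to propynal F2.
- F2 adds to diene 16 to give 6,6-dimethylcyclohexa-1,4-diene-1-carbaldehyde F3.
- The oxidation used in step 10 turns F3 into 6,6-dimethyl-3-oxocyclohexa-1,4-diene-1-carbaldehyde F4, whose C10 still carries hydrogen and is open to attack.
- The same benzoxazolium activation turns F1 into the alkoxybenzoxazoline F5.
- Irradiation of F5 with the iridium catalyst and F4 (2 equiv, 0.3 M) is an ordinary deoxygenative Giese addition and gives the C9–C10 adduct F6.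
- LiN(SiMe3)2 (2.1 equiv, THF, −78 to 0 °C) then closes the lactone by C-alkylation of the C10 dienolate with the chloromethyl ester, with the bulky side of ring A turned outward.
- A quench with acetic acid at −78 °C protonates the aldehyde enolate kinetically and gives 21.

Step 6 may fail because the hindered endo aldol may not be reached fast enough.

Step 4 may give a low yield or attack the enol acetate. The fallback sets out from 5 and comes back at 7.
- Ene-type chlorination with Ca(OCl)2 and CO2 in CH2Cl2/H2O gives the allylic chloride F7.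
- A Kornblum-type oxidation with N-methylmorpholine N-oxide in MeCN gives enal 7.

**Further compounds**
F1 | step 12 | chloromethyl ester of 13 | c1ccccc1SCC1[C@@H]2CC[C@@H](O)[C@](C2)(C(=O)OCCl)[C@@H]1OC(C)=O
F2 | step 12 | propynal | C#CC=O
F3 | step 12 | 6,6-dimethylcyclohexa-1,4-diene-1-carbaldehyde | O=CC1=CCC=CC1(C)C
F4 | step 12 | 6,6-dimethyl-3-oxocyclohexa-1,4-diene-1-carbaldehyde | O=CC1=CC(=O)C=CC1(C)C
F5 | step 12 | alkoxybenzoxazoline derived from F1 | c1ccccc1SCC1[C@@H]2CC[C@@H](OC3Oc4c(C(C)(C)C)cc(C(C)(C)C)cc4N3c3ccccc3)[C@](C2)(C(=O)OCCl)[C@@H]1OC(C)=O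
F6 | step 12 | C9–C10 Giese adduct (C10 and C5 labile) | c1ccccc1SCC1[C@@H]2CC[C@@H](C3C(C=O)C(C)(C)C=CC3=O)[C@](C2)(C(=O)OCCl)[C@@H]1OC(C)=O
F7 | step 4 | allyl (5R)-2-acetoxy-5-(3-chloroprop-1-en-2-yl)cyclohex-1-ene-1-carboxylate | C=C(CCl)[C@@H]1CCC(OC(C)=O)=C(C1)C(=O)OCC=C
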